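At the reading time, 2.5 h, the four earlier runs stood at 24%, 24%, 25% and 25% target, against a scatter of 1.5 percentage points, though starting material ranged from 0.050 M to 0.10 M and protic impurity from 2 mM to 3 mM.

| flask | starting material | partner | protic impurity | remark | time |
|---|---|---|---|---|---|
| ash | 0.10 M | 0.80 equiv | 2 mM | run made earlier |  |
| oak | 0.050 M | 0.80 equiv | 2 mM | run made earlier |  |
| birch | 0.075 M | 0.80 equiv | 2 mM | run made earlier |  |
| elm | 0.10 M | 0.80 equiv | 3 mM | run made earlier |  |
| south | 0.10 M | 0.800 equiv (fed, over 1.5 h) | 2.00 mM | all else is in the flask from the start; the feed brings no volume worth counting | 2.5 h |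
| west | 0.10 M (fed, over 1.5 h) | 0.800 equiv | 2.00 mM | all else is in the flask from the start; the feed brings no volume worth counting | 2.5 h |
| north-west | 0.10 M | 0.800 equiv | 2.00 mM | everything together at the start | 2.5 h |

| run | time / h | target / % | starting material / % |
|---|---|---|---|
| ash | 0.167 | 1 | 80 |
| ash | 0.500 | 6 | 51 |
| ash | 0.833 | 13 | 34 |
| ash | 1.33 | 18 | 19 |
| ash | 2.00 | 22 | 11 |
| ash | 2.50 | 24 | 7 |
| oak | 0.167 | 1 | 82 |
| oak | 0.500 | 8 | 56 |
| oak | 0.833 | 9 | 38 |
| oak | 1.33 | 17 | 20 |
| oak | 2.00 | 22 | 13 |
| oak | 2.50 | 24 | 6 |
| birch | 0.167 | 1 | 82 |
| birch | 0.500 | 7 | 50 |
| birch | 0.833 | 13 | 35 |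
| birch | 1.33 | 18 | 21 |
| birch | 2.00 | 21 | 12 |
| birch | 2.50 | 25 | 7 |
| elm | 0.200 | 3 | 78 |
| elm | 0.417 | 6 | 58 |
| elm | 0.667 | 11 | 42 |
| elm | 1.33 | 19 | 23 |
| elm | 2.50 | 25 | 6 |

(each reading ± 1.5 percentage points)

- a reading or a percentage of target counts all its forms, free or not
- a reading of starting material is of its free form alone

- the flask with the highest amount of target, in percent of the starting material charged ("all alike" if they lie within 1.5 percentage points) (south / west / north-west / all alike)
- final target, as a percentage of the starting material charged, in south
- final target, as a percentage of the starting material charged, in west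
- final target, as a percentage of the starting material charged, in north-west

Two chemists read these runs differently. The first says that if the share of target does not follow concentration, a feed merely costs time. She reckons with the mean presence, 0.700 here: the share of a charge that has entered, averaged over the run (a time average of the dose). For a steady feed it is one less the feed time over twice the run time. She scales the reading of ash, charged like north-west, by this presence and gets 16.8% for south and for west alike, with north-west ahead at 24%.

The second, who made the forecast, looks at how the target grows within a run. In ash, 1% target stood beside 80% starting material at 0.167 h, and 24% beside 7% at 2.50 h. Her words are: "Target per unit of starting material lost rises with conversion". She forecasts 15% for south, 26% for west and 24.5% for north-west, so west leads.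

The simulation gives 17.0% in south, 26.6% in west and 24.9% in north-west, so west leads, by 1.7 points against a margin of 1.5 points.

    starting material ⇌ open intermediate (K = 3.00, k = 0.0204 min⁻¹)
    partner → second intermediate (k = 0.00890 min⁻¹)
    open intermediate + second intermediate → target (k = 5.45 L mol⁻¹ min⁻¹)
    2 open intermediate → homo product (k = 4.51 L mol⁻¹ min⁻¹)
    partner + protic impurity → quenched reagent (k = 7.19 L mol⁻¹ min⁻¹)
    starting material + target ⇌ idle adduct, settled at all times (K = 20.0 L mol⁻¹)
    partner ⇌ dormant form (K = 2.70, k = 0.0268 min⁻¹)

West over north-west is 1.07, where the first view put the mean presence of 0.700. South over north-west is 0.683, but this nearness shows no feed costing time: south kept 6.11% starting material against 6.88% in north-west, and ended with 72.9% homo product against 62.4%. The first view's region is the runs charged at the start, where ash at 0.10 M and oak at 0.050 M both read 24% target. For a neighbour of south at 0.025 M starting material, the mean presence again gives 16.8%, and that neighbour ended at 13.1%.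

The data stem from a simulated flask with made-up constants, and the scatter is random.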